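The strategy exploits ring B, the seven-membered ring (C1, C5–C10): its C7–C8–C9 segment carries C11 on C7 and oxygen on C8 and is flanked by C6 and C10, the exocyclic carbons on C5 and C1 of ring A, the cyclopentane (C1–C5). Cutting C6–C7 and C9–C10 gives a 2-siloxyvinyl rhodium carbene and an s-cis diene C6=C5–C1=C10. One cyclopropanation/Cope cascade forms both bonds, closes ring B, sets C10 and delivers a masked C7/C8 β-keto ester plus a C1=C5 alkene one proton shift away from the C4=C5 enone. The diene precursor is an (E)-ethylidene methylene cyclopentane whose cis C3 silyl ether and C4 methyl shield the α-face.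

Key step: step 8

Remark: guaiane numbering and α/β faces are used for all intermediates; TBS = tert-butyldimethylsilyl. In the target (1R,7S,8R,10S), H-1, the C10 methyl, the C8 propanoyloxy group and C11 on C7 all lie on the β-face, so the C7/C8 cis-hydroxy ester must be syn to the C10 methyl.

Assumption: Rh2(R-PTAD)4 in step 8 and the (R,R)-TsDPEN complex in step 10 are taken as the antipodes matched to β-face carbene delivery at C6 and α-face hydride delivery at C8; one pilot run with each antipode settles this, and the mirror-image catalyst would be used with no other change.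

Step 1
Reactants: 1 methyl acetoacetate
Product: 2 methyl 2-diazo-3-oxobutanoate
Conditions: p-ABSA, Et3N, MeCN, 0 °C → rt
Reagents that add atoms: 4-acetamidobenzenesulfonyl azide, CC(=O)Nc1ccc(cc1)S(=O)(=O)N=[N+]=[N-]
Why: Regitz diazo transfer to the doubly activated methylene of a β-keto ester is general and needs only an amine base.

Step 2
Reactants: 2 methyl 2-diazo-3-oxobutanoate
Product: 3 methyl 3-[(tert-butyldimethylsilyl)oxy]-2-diazobut-3-enoate
Conditions: TBSOTf, Et3N, CH2Cl2, 0 °C; made immediately before step 8 and used at once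
Reagents that add atoms: tert-butyldimethylsilyl trifluoromethanesulfonate, CC(C)(C)[Si](C)(C)OS(=O)(=O)C(F)(F)F
Why: Soft enolisation and O-silylation of the methyl ketone with a silyl triflate and an amine is the standard entry to 2-siloxyvinyl diazoacetates and leaves the diazo group untouched.

Step 3
Reactants: 4 (R)-but-3-yn-2-ol
Product: 5 (R)-but-3-yn-2-yl methanesulfonate
Conditions: MsCl, Et3N, CH2Cl2, −78 °C → 0 °C
Reagents that add atoms: methanesulfonyl chloride, CS(=O)(=O)Cl
Why: O-Sulfonylation does not involve the stereocentre, so the R configuration is retained.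

Step 4
Reactants: 6 pent-3-yn-1-ol
Product: 7 pent-3-ynal
Conditions: Dess–Martin periodinane, CH2Cl2, 0 °C → rt; filtered through a short silica pad, solution used at once
Reagents that add atoms: none
Why: Dess–Martin oxidation is fast and non-basic, which avoids isomerisation of the β,γ-alkynyl aldehyde to the allenal.

Step 5
Reactants: 5 (R)-but-3-yn-2-yl methanesulfonate; 7 pent-3-ynal
Product: 9 (3S,4R)-3-methylocta-1,6-diyn-4-ol, via allenylindium iodide mesylate 8 (not isolated)
Conditions: Pd(dppf)Cl2 (5 mol %), InI (1.4 equiv), THF/HMPA 3:1, rt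
Reagents that add atoms: none
Why: Marshall propargylation: zerovalent palladium formed in situ displaces the mesylate anti (SN2′), transmetalation to indium gives allenylindium 8 of fixed axial configuration, and its addition to the aldehyde through a cyclic SE2′ transition state transfers that chirality to the methyl-bearing carbon (guaiane C4, S) and, by the anti preference, fixes the carbinol carbon (guaiane C3, R).

Step 6
Reactants: 9 (3S,4R)-3-methylocta-1,6-diyn-4-ol
Product: 10 tert-butyldimethyl{[(3S,4R)-3-methylocta-1,6-diyn-4-yl]oxy}silane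
Conditions: TBSOTf, 2,6-lutidine, CH2Cl2, −78 → 0 °C
Reagents that add atoms: tert-butyldimethylsilyl trifluoromethanesulfonate, CC(C)(C)[Si](C)(C)OS(=O)(=O)C(F)(F)F
Why: Silylation of a secondary alcohol with a silyl triflate and a hindered pyridine base is reliable and does not touch either stereocentre or the alkynes.

Step 7
Reactants: 10 tert-butyldimethyl{[(3S,4R)-3-methylocta-1,6-diyn-4-yl]oxy}silane
Product: 11 tert-butyl{[(1R,2S,4E)-4-ethylidene-2-methyl-3-methylidenecyclopentyl]oxy}dimethylsilane (guaiane C3 R, C4 S; both substituents α)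
Conditions: Pd2(dba)3·CHCl3 (2.5 mol %), P(o-tol)3 (10 mol %), AcOH (2 equiv), Et3SiH (5 equiv), benzene, rt
Reagents that add atoms: none
Why: Palladium-catalysed reductive cyclisation of a 1,6-diyne: an acetatopalladium hydride adds syn across the terminal alkyne, 5-exo carbopalladation of the internal alkyne is again syn and the vinylpalladium is reduced by the silane with retention, so the ethylidene methyl ends up outside the diene (E) while C3 and C4 are not touched.

Step 8
Reactants: 11 tert-butyl{[(1R,2S,4E)-4-ethylidene-2-methyl-3-methylidenecyclopentyl]oxy}dimethylsilane; 3 methyl 3-[(tert-butyldimethylsilyl)oxy]-2-diazobut-3-enoate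
Product: 13 methyl (2R,3S,8S)-2,6-bis(TBSO)-3,8-dimethyl-1,2,3,4,7,8-hexahydroazulene-5-carboxylate, via cis-divinylcyclopropane 12 (not isolated)
Conditions: Rh2(R-PTAD)4 (1 mol %), hexanes, −26 °C → rt, 3 (1.5 equiv) added over 2 h; then 50 °C, 1 h
Reagents that add atoms: none
Why: The dirhodium tetracarboxylate decomposes 3 to a donor/acceptor rhodium vinylcarbene that adds in a concerted, asynchronous [2+1] fashion to the unhindered C5=C6 methylene (carbene carbon C7 to C6) and leaves the siloxyvinyl group cis to the C1=C10 vinyl on the spiro carbon, so that 12 is a cis-1,2-divinylcyclopropane. 12 then undergoes the divinylcyclopropane-to-cycloheptadiene Cope rearrangement through a boat transition state, C9 bonding to C10 while C5–C7 breaks, so ring B is closed in the [3,3]-sigmatropic mode and the net result is a formal [4+3] cycloaddition. The closest known reaction type is the rhodium-catalysed tandem cyclopropanation/Cope rearrangement of 2-siloxyvinyl diazoacetates with 1,3-dienes. The only new stereocentre, C10, is fixed by the diene face attacked and by the (E)-ethylidene geometry, because the Cope step is stereospecific: delivery of the three-carbon unit to the β-face with the methyl in the outside position gives 10S. The β-face is selected twice, by the cis C3 silyl ether and C4 methyl that block the α-face next to C5 and by the matched chiral catalyst. Site selectivity for C5=C6 over the trisubstituted C1=C10 rests on the strong preference of donor/acceptor carbenes for a terminal methylene carbon, and the ring-locked s-cis diene with an inside hydrogen at C10 keeps the boat transition state accessible.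

Step 9
Reactants: 13 methyl (2R,3S,8S)-2,6-bis(TBSO)-3,8-dimethyl-1,2,3,4,7,8-hexahydroazulene-5-carboxylate
Product: 14 methyl (2R,3S,8S)-2-(TBSO)-3,8-dimethyl-6-oxo-1,2,3,4,5,6,7,8-octahydroazulene-5-carboxylate (guaiane C7 epimers, partly enolised)
Conditions: TBAF (1.05 equiv), AcOH (1.2 equiv), THF, −40 °C
Reagents that add atoms: none
Why: Fluoride-mediated cleavage of a silyl enol ether whose leaving group is a stabilised β-keto ester enolate is far faster at −40 °C than cleavage of the secondary alkyl silyl ether at C3, and the acetic acid buffer protonates the enolate at once.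

Step 10
Reactants: 14 methyl (2R,3S,8S)-2-(TBSO)-3,8-dimethyl-6-oxo-1,2,3,4,5,6,7,8-octahydroazulene-5-carboxylate
Product: 15 methyl (2R,3S,5S,6R,8S)-2-(TBSO)-6-hydroxy-3,8-dimethyl-1,2,3,4,5,6,7,8-octahydroazulene-5-carboxylate (guaiane 7S,8R; 8β-OH cis to 7β-CO2Me and syn to the C10 methyl)
Conditions: RuCl(p-cymene)[(R,R)-TsDPEN] (3 mol %), HCO2H/Et3N (5:2), CH2Cl2, 30 °C
Reagents that add atoms: none
Why: Noyori–Ikariya transfer hydrogenation under dynamic kinetic resolution: C7 epimerises quickly through the enol, the ruthenium hydride is delivered to the α-face of C8 (anti to the C10 methyl) of the epimer whose ester lies on the β-face, and the outer-sphere transition state therefore gives the 8β-alcohol (8R) cis to the 7β-ester (7S), the cis outcome being the known one for cyclic β-keto esters with this catalyst class.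

Step 11
Reactants: 15 methyl (2R,3S,5S,6R,8S)-2-(TBSO)-6-hydroxy-3,8-dimethyl-1,2,3,4,5,6,7,8-octahydroazulene-5-carboxylate
Product: 17 (3R,4S,7S,8R,10S)-3-(TBSO)guai-1(5)-ene-8,11-diol, via methyl ketone 16 (not isolated)
Conditions: MeMgBr (6 equiv), LaCl3·2LiCl (0.3 equiv), THF, −20 °C → rt
Reagents that add atoms: methylmagnesium bromide, C[Mg]Br
Why: Double Grignard addition to the ester by way of methyl ketone 16: the C8 alkoxide formed first is inert, LaCl3·2LiCl favours carbonyl addition over enolisation and retro-aldol cleavage, and C7 and C8 are therefore carried through unchanged.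

Step 12
Reactants: 17 (3R,4S,7S,8R,10S)-3-(TBSO)guai-1(5)-ene-8,11-diol
Product: 18 (3R,4S,7S,8R,10S)-3-(TBSO)-11-hydroxyguai-1(5)-en-8-yl propanoate
Conditions: (EtCO)2O (1.5 equiv), pyridine, DMAP (0.1 equiv), CH2Cl2, 0 °C → rt
Reagents that add atoms: propanoic anhydride, CCC(=O)OC(=O)CC
Why: DMAP-catalysed acylation is much faster at the secondary C8 hydroxyl than at the tertiary C11 hydroxyl, so a small excess of anhydride at low temperature gives the mono-ester.

Step 13
Reactants: 18 (3R,4S,7S,8R,10S)-3-(TBSO)-11-hydroxyguai-1(5)-en-8-yl propanoate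
Product: 19 (3R,4S,7S,8R,10S)-11-acetoxy-3-(TBSO)guai-1(5)-en-8-yl propanoate
Conditions: Ac2O (10 equiv), Et3N, DMAP (1.5 equiv), CH2Cl2, 40 °C
Reagents that add atoms: acetic anhydride, CC(=O)OC(C)=O
Why: With stoichiometric DMAP the N-acetylpyridinium salt acetylates even the hindered tertiary C11 alcohol (Steglich-type acylation), and migration of the propanoyl group from the secondary to the tertiary oxygen is thermodynamically uphill.

Step 14
Reactants: 19 (3R,4S,7S,8R,10S)-11-acetoxy-3-(TBSO)guai-1(5)-en-8-yl propanoate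
Product: 20 (3R,4S,7S,8R,10S)-11-acetoxy-3-hydroxyguai-1(5)-en-8-yl propanoate
Conditions: HF·pyridine, pyridine, THF, 0 °C → rt
Reagents that add atoms: none
Why: Buffered HF·pyridine cleaves the secondary silyl ether by fluoride attack at silicon under conditions that leave both esters and the tetrasubstituted alkene alone.

Step 15
Reactants: 20 (3R,4S,7S,8R,10S)-11-acetoxy-3-hydroxyguai-1(5)-en-8-yl propanoate
Product: 22 (1R,7S,8R,10S)-11-acetoxy-3-oxoguai-4-en-8-yl propanoate (target), via β,γ-unsaturated ketone 21 (not isolated)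
Conditions: Dess–Martin periodinane, CH2Cl2, 0 °C → rt; aq. Na2S2O3/NaHCO3 wash; then DBU (0.3 equiv), toluene, rt
Reagents that add atoms: none
Why: Dess–Martin oxidation gives β,γ-unsaturated ketone 21, from which the amidine removes the doubly activated C4 hydrogen (β-face, since the C4 methyl is α) and returns it to C1 on the same face within the contact ion pair (suprafacial 1,3-prototropic shift), which gives the tetrasubstituted cyclopentenone as the thermodynamic sink and H-1β (1R), the epimer also expected at equilibrium because C2 is then trans to the C10 methyl.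

Compound list
1 | methyl acetoacetate | CC(=O)CC(=O)OC | starting material
2 | methyl 2-diazo-3-oxobutanoate | COC(=O)C(=[N+]=[N-])C(C)=O | intermediate
3 | methyl 3-[(tert-butyldimethylsilyl)oxy]-2-diazobut-3-enoate | COC(=O)C(=[N+]=[N-])C(=C)O[Si](C)(C)C(C)(C)C | intermediate
4 | (R)-but-3-yn-2-ol | C[C@@H](O)C#C | starting material
5 | (R)-but-3-yn-2-yl methanesulfonate | C[C@@H](OS(C)(=O)=O)C#C | intermediate
6 | pent-3-yn-1-ol | CC#CCCO | starting material
7 | pent-3-ynal | CC#CCC=O | intermediate
8 | (P)-(buta-1,2-dien-1-yl)iodoindium methanesulfonate (allenylindium, not isolated) | [H]C(C)=[C@]=C([H])[In](I)OS(C)(=O)=O | intermediate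
9 | (3S,4R)-3-methylocta-1,6-diyn-4-ol | C#C[C@H](C)[C@H](O)CC#CC | intermediate
10 | tert-butyldimethyl{[(3S,4R)-3-methylocta-1,6-diyn-4-yl]oxy}silane | C#C[C@H](C)[C@H](O[Si](C)(C)C(C)(C)C)CC#CC | intermediate
11 | tert-butyl{[(1R,2S,4E)-4-ethylidene-2-methyl-3-methylidenecyclopentyl]oxy}dimethylsilane | C/C=C1\C[C@@H](O[Si](C)(C)C(C)(C)C)[C@@H](C)C1=C | intermediate
12 | methyl (1S,3S,4S,5R,7E)-5-(TBSO)-1-[1-(TBSO)ethenyl]-7-ethylidene-4-methylspiro[2.4]heptane-1-carboxylate (cis-divinylcyclopropane, not isolated) | COC(=O)[C@@]1(C(=C)O[Si](C)(C)C(C)(C)C)C[C@]12/C(=C/C)C[C@@H](O[Si](C)(C)C(C)(C)C)[C@H]2C | intermediate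
13 | methyl (2R,3S,8S)-2,6-bis(TBSO)-3,8-dimethyl-1,2,3,4,7,8-hexahydroazulene-5-carboxylate | COC(=O)C1=C(O[Si](C)(C)C(C)(C)C)C[C@H](C)C2=C(C1)[C@H](C)[C@H](O[Si](C)(C)C(C)(C)C)C2 | intermediate
14 | methyl (2R,3S,8S)-2-(TBSO)-3,8-dimethyl-6-oxo-1,2,3,4,5,6,7,8-octahydroazulene-5-carboxylate (C5 of the azulene = guaiane C7, epimers/enol) | COC(=O)C1C(=O)C[C@H](C)C2=C(C1)[C@H](C)[C@H](O[Si](C)(C)C(C)(C)C)C2 | intermediate
15 | methyl (2R,3S,5S,6R,8S)-2-(TBSO)-6-hydroxy-3,8-dimethyl-1,2,3,4,5,6,7,8-octahydroazulene-5-carboxylate | O[C@@H]1C[C@H](C)C2=C(C[C@@H]1C(=O)OC)[C@H](C)[C@H](O[Si](C)(C)C(C)(C)C)C2 | intermediate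
16 | 1-[(2R,3S,5S,6R,8S)-2-(TBSO)-6-hydroxy-3,8-dimethyl-1,2,3,4,5,6,7,8-octahydroazulen-5-yl]ethan-1-one (methyl ketone, not isolated) | O[C@@H]1C[C@H](C)C2=C(C[C@@H]1C(C)=O)[C@H](C)[C@H](O[Si](C)(C)C(C)(C)C)C2 | intermediate
17 | (3R,4S,7S,8R,10S)-3-(TBSO)guai-1(5)-ene-8,11-diol | O[C@@H]1C[C@H](C)C2=C(C[C@@H]1C(C)(C)O)[C@H](C)[C@H](O[Si](C)(C)C(C)(C)C)C2 | intermediate
18 | (3R,4S,7S,8R,10S)-3-(TBSO)-11-hydroxyguai-1(5)-en-8-yl propanoate | CCC(=O)O[C@@H]1C[C@H](C)C2=C(C[C@@H]1C(C)(C)O)[C@H](C)[C@H](O[Si](C)(C)C(C)(C)C)C2 | intermediate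
19 | (3R,4S,7S,8R,10S)-11-acetoxy-3-(TBSO)guai-1(5)-en-8-yl propanoate | CCC(=O)O[C@@H]1C[C@H](C)C2=C(C[C@@H]1C(C)(C)OC(C)=O)[C@H](C)[C@H](O[Si](C)(C)C(C)(C)C)C2 | intermediate
20 | (3R,4S,7S,8R,10S)-11-acetoxy-3-hydroxyguai-1(5)-en-8-yl propanoate | CCC(=O)O[C@@H]1C[C@H](C)C2=C(C[C@@H]1C(C)(C)OC(C)=O)[C@H](C)[C@H](O)C2 | intermediate
21 | (4S,7S,8R,10S)-11-acetoxy-3-oxoguai-1(5)-en-8-yl propanoate (β,γ-unsaturated ketone, not isolated) | CCC(=O)O[C@@H]1C[C@H](C)C2=C(C[C@@H]1C(C)(C)OC(C)=O)[C@H](C)C(=O)C2 | intermediate
22 | (1R,7S,8R,10S)-11-acetoxy-3-oxoguai-4-en-8-yl propanoate | CCC(=O)O[C@@H]1C[C@H](C)[C@H]2CC(=O)C(C)=C2C[C@@H]1C(C)(C)OC(C)=O | target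

Total step count: 15. Longest linear sequence: 12 steps (6 → 22 through steps 4–15; equally 4 → 22 through steps 3 and 5–15).

Steps most likely to fail

Step 8. The carbene may be delivered to the α-face or to the C1=C10 alkene, or the cyclopropane may form with the siloxyvinyl group trans to the C1 vinyl, which does not undergo the Cope rearrangement at low temperature. Allylic C–H insertion at C2 or C4, or decomposition of the labile diazo compound 3 before it meets the catalyst, may also lower the yield. The fallback separates the two events and starts from diene 11 and the stable diazo keto ester 2. Cyclopropanation of the C5=C6 methylene with Rh2(esp)2 in CH2Cl2 under substrate control should give methyl (1S,3S,4S,5R,7E)-1-acetyl-5-(TBSO)-7-ethylidene-4-methylspiro[2.4]heptane-1-carboxylate F1. TBSOTf/Et3N then converts the acetyl group into its silyl enol ether, which is divinylcyclopropane 12, and warming gives 13, where the route is rejoined. Any C7 epimer of F1 would be equilibrated thermally (toluene, 110 °C) through reversible opening of the donor–acceptor bond C5–C7.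

Step 10. A mismatch between catalyst and substrate may erode face selectivity at C8, C7 epimerisation may be slower than reduction (trans isomer), or the C3 silyl ether may be partly lost in the acidic medium. The fallback replaces catalyst control by chelation control and starts from 14. Zn(BH4)2 in Et2O at −20 °C should reduce the six-membered zinc chelate of the β-keto ester from the face of H-7, which gives the cis relationship, while the C10 methyl, pushed pseudoaxial by allylic strain with C2, screens the β-face of C8. The product is again hydroxy ester 15, so no further compound arises (F0).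

Step 15. The ion pair may dissociate so that C1 is protonated from either face, alkene migration may be incomplete, or esters may be lost if harsher base is needed. The fallback moves enone formation to an ester-free, base-stable intermediate and relies on full thermodynamic equilibration; it starts from diol 17. 2-Methoxypropene/PPTS gives (3R,4S,7S,8R,10S)-3-(TBSO)-8,11-(isopropylidenedioxy)guai-1(5)-ene F2, and TBAF gives (3R,4S,7S,8R,10S)-8,11-(isopropylidenedioxy)guai-1(5)-en-3-ol F3. Dess–Martin oxidation followed by NaOMe/MeOH gives (1R,7S,8R,10S)-8,11-(isopropylidenedioxy)guai-4-en-3-one F4, with C1 equilibrated and any epimer separable and recyclable at this stage. Aqueous AcOH (80%) gives (1R,7S,8R,10S)-8,11-dihydroxyguai-4-en-3-one F5, and propanoic anhydride/pyridine/DMAP gives (1R,7S,8R,10S)-11-hydroxy-3-oxoguai-4-en-8-yl propanoate F6. Ac2O/DMAP/Et3N then gives 22, where the route is rejoined.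

Further compounds
F1 | step 8 | methyl (1S,3S,4S,5R,7E)-1-acetyl-5-(TBSO)-7-ethylidene-4-methylspiro[2.4]heptane-1-carboxylate | COC(=O)[C@@]1(C(C)=O)C[C@]12/C(=C/C)C[C@@H](O[Si](C)(C)C(C)(C)C)[C@H]2C
F0 | step 10 | none | none
F2 | step 15 | (3R,4S,7S,8R,10S)-3-(TBSO)-8,11-(isopropylidenedioxy)guai-1(5)-ene | CC1(C)O[C@@H]2C[C@H](C)C3=C(C[C@@H]2C(C)(C)O1)[C@H](C)[C@H](O[Si](C)(C)C(C)(C)C)C3
F3 | step 15 | (3R,4S,7S,8R,10S)-8,11-(isopropylidenedioxy)guai-1(5)-en-3-ol | CC1(C)O[C@@H]2C[C@H](C)C3=C(C[C@@H]2C(C)(C)O1)[C@H](C)[C@H](O)C3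
F4 | step 15 | (1R,7S,8R,10S)-8,11-(isopropylidenedioxy)guai-4-en-3-one | CC1(C)O[C@@H]2C[C@H](C)[C@H]3CC(=O)C(C)=C3C[C@@H]2C(C)(C)O1
F5 | step 15 | (1R,7S,8R,10S)-8,11-dihydroxyguai-4-en-3-one | O[C@@H]1C[C@H](C)[C@H]2CC(=O)C(C)=C2C[C@@H]1C(C)(C)O
F6 | step 15 | (1R,7S,8R,10S)-11-hydroxy-3-oxoguai-4-en-8-yl propanoate | CCC(=O)O[C@@H]1C[C@H](C)[C@H]2CC(=O)C(C)=C2C[C@@H]1C(C)(C)O
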